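The pyridine ring A (C1, N2, C3, C4, C4a, C7a) is cut into three triple bonds: the C4≡C4a and C7a≡C1 alkynes of a 1,6-diyne, linked by the C5–C6–C7 tether that already holds both quaternary stereocentres and the C7 ketone, and the N2≡C3 nitrile that carries the finished (S)-dienyl chain. One cobalt-catalysed [2+2+2] cocyclisation forms C4a–C7a, C3–C4 and N2–C1 and so closes the cyclopentanone ring B and ring A together. The diyne has SiMe3 on the C1 terminus to orient the nitrile and a triethylsilyl ether on the C5 oxygen to block retro-aldol cleavage; both silyl groups leave in one final step.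

Key step: step 10

Remark on the chemistry: atoms are numbered as in 6,7-dihydro-5H-cyclopenta[c]pyridine; the SMILES of the target corresponds to (5R,6S) with an (S) side-chain centre and (1E,3E) geometry, and (R)-lactic acid is the enantiomer that supplies C6 with retention.

Step 1
Reactants: 1 (R)-lactic acid
Product: 2 (2R,5R)-2-tert-butyl-5-methyl-1,3-dioxolan-4-one (cis acetal)
Conditions: pivalaldehyde, TsOH·H2O (cat.), H2SO4 (cat.), pentane, reflux, Dean–Stark; crystallisation from pentane at −78 °C
Reagents that add atoms: pivalaldehyde CC(C)(C)C=O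
Why: Acid-catalysed acetalisation with removal of water (template for self-regeneration of the stereocentre); the lactic acid centre is not touched and the cis acetal, the thermodynamic isomer, is enriched by crystallisation.

Step 2
Reactants: 2 (2R,5R)-2-tert-butyl-5-methyl-1,3-dioxolan-4-one
Product: 4 methyl 2-[(2R,4S)-2-tert-butyl-4-methyl-5-oxo-1,3-dioxolan-4-yl]-2-oxoacetate, via lithium enolate 3 (not isolated)
Conditions: LiN(iPr)2, THF, −78 °C; enolate cannulated into ClCOCO2Me (3 equiv), THF, −78 °C
Reagents that add atoms: methyl chlorooxoacetate COC(=O)C(=O)Cl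
Why: Claisen-type C-acylation of a lithium ester enolate with an acid chloride (inverse addition suppresses O-acylation and aldol addition of 3 to the product); the tert-butyl group shields one face of the planar enolate, so the oxalyl carbon enters trans to it and replaces the former C–H with retention, setting the quaternary centre that becomes C6.

Step 3
Reactants: 4 methyl 2-[(2R,4S)-2-tert-butyl-4-methyl-5-oxo-1,3-dioxolan-4-yl]-2-oxoacetate
Product: 5 methyl (2R)-2-[(2R,4S)-2-tert-butyl-4-methyl-5-oxo-1,3-dioxolan-4-yl]-2-hydroxybut-3-ynoate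
Conditions: HC≡CMgBr (0.5 M in THF, 1.2 equiv), THF, −78 °C; AcOH, −78 °C
Reagents that add atoms: ethynylmagnesium bromide C#C[Mg]Br
Why: Grignard 1,2-addition to the ketone of the α-keto ester, the most electrophilic carbonyl present; under polar Felkin–Anh control (magnesium held by the 1,2-dicarbonyl unit, the weakly basic acylal oxygen not chelating) the acetylide comes in anti to the ring C–O bond and passes the flat lactone carbonyl instead of the methyl group, i.e. onto the Si face of the ketone, which should give the (2R) carbinol that becomes C5, and the cold quench forestalls retro-aldol cleavage.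

Step 4
Reactants: 5 methyl (2R)-2-[(2R,4S)-2-tert-butyl-4-methyl-5-oxo-1,3-dioxolan-4-yl]-2-hydroxybut-3-ynoate
Product: 6 methyl (2R)-2-[(2R,4S)-2-tert-butyl-4-methyl-5-oxo-1,3-dioxolan-4-yl]-2-[(triethylsilyl)oxy]but-3-ynoate
Conditions: Et3SiOTf, 2,6-lutidine, CH2Cl2, 0 °C → rt
Reagents that add atoms: triethylsilyl trifluoromethanesulfonate CC[Si](CC)(CC)OS(=O)(=O)C(F)(F)F
Why: Silylation of a hindered tertiary alcohol with a silyl triflate and lutidine; the ether removes the retro-aldol pathway, leaves a single free hydroxyl for the later methylation and touches no stereocentre.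

Step 5
Reactants: 6 methyl (2R)-2-[(2R,4S)-2-tert-butyl-4-methyl-5-oxo-1,3-dioxolan-4-yl]-2-[(triethylsilyl)oxy]but-3-ynoate; 7 ethynyltrimethylsilane
Product: 10 methyl (2R,3S)-2-ethynyl-3-hydroxy-3-methyl-4-oxo-2-[(triethylsilyl)oxy]-6-(trimethylsilyl)hex-5-ynoate, via lithium (trimethylsilyl)acetylide 8 (not isolated), via lithium hemiketal alkoxide 9 (not isolated)
Conditions: 7 (2.6 equiv), n-BuLi (2.5 equiv), THF, −78 °C; then 6, −78 → −40 °C; AcOH, −78 °C; aq. NaHCO3, silica gel
Reagents that add atoms: none
Why: Single addition of a lithium acetylide to a lactone carbonyl (here an acylal-activated one), a standard ynone synthesis: the tetrahedral alkoxide 9 persists until the acidic quench, so no second addition occurs, and on work-up it opens with loss of pivalaldehyde to the α-hydroxy ynone, while the methyl ester on the silyloxy-bearing quaternary carbon is too hindered to compete, the extra acetylide only deprotonates the alkyne C–H reversibly, and both stereocentres are spectators.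

Step 6
Reactants: 10 methyl (2R,3S)-2-ethynyl-3-hydroxy-3-methyl-4-oxo-2-[(triethylsilyl)oxy]-6-(trimethylsilyl)hex-5-ynoate
Product: 11 methyl (2R,3S)-2-ethynyl-3-methoxy-3-methyl-4-oxo-2-[(triethylsilyl)oxy]-6-(trimethylsilyl)hex-5-ynoate
Conditions: MeOTf (5 equiv), 2,6-di-tert-butyl-4-methylpyridine (6 equiv), CH2Cl2, 40 °C, sealed tube
Reagents that add atoms: methyl trifluoromethanesulfonate COS(=O)(=O)C(F)(F)F
Why: O-methylation of a neutral hindered alcohol with a hard methylating agent and a non-nucleophilic pyridine base; no alkoxide is formed, so neither retro-aldol cleavage of the C2–C3 bond nor 1,4-silyl migration can start, and the configuration at both centres is kept.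

Step 7
Reactants: 12 (S)-2-methylbutan-1-ol
Product: 13 (S)-2-methylbutanal
Conditions: TEMPO (cat.), KBr (cat.), NaOCl, NaHCO3, CH2Cl2/H2O, 0 °C; distillation
Reagents that add atoms: none
Why: Anelli oxidation of a primary alcohol through the oxoammonium cycle; it is fast, cold and buffered, so the α-stereocentre should not epimerise.

Step 8
Reactants: 13 (S)-2-methylbutanal
Product: 14 (2E,4S)-2,4-dimethylhex-2-enal
Conditions: Ph3P=C(CH3)CHO, toluene, 80 °C
Reagents that add atoms: 2-(triphenylphosphoranylidene)propanal CC(C=O)=P(c1ccccc1)(c1ccccc1)c1ccccc1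
Why: Wittig olefination with a stabilised ylide, which is (E)-selective and too weakly basic to epimerise the aldehyde; the conjugated α-substituted product does not compete for the ylide.

Step 9
Reactants: 14 (2E,4S)-2,4-dimethylhex-2-enal
Product: 15 (2E,4E,6S)-4,6-dimethylocta-2,4-dienenitrile
Conditions: (EtO)2P(O)CH2CN, NaH, THF, 0 °C → rt; minor (2Z) isomer removed by chromatography
Reagents that add atoms: diethyl (cyanomethyl)phosphonate CCOP(=O)(CC#N)OCC
Why: Horner–Wadsworth–Emmons olefination with a cyano-stabilised phosphonate anion, which should give mainly the (2E) alkenenitrile with an α-branched enal; the existing alkene and the stereocentre are spectators.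

Step 10
Reactants: 11 methyl (2R,3S)-2-ethynyl-3-methoxy-3-methyl-4-oxo-2-[(triethylsilyl)oxy]-6-(trimethylsilyl)hex-5-ynoate; 15 (2E,4E,6S)-4,6-dimethylocta-2,4-dienenitrile
Product: 16 methyl (5R,6S)-3-[(1E,3E,5S)-3,5-dimethylhepta-1,3-dien-1-yl]-6-methoxy-6-methyl-7-oxo-5-[(triethylsilyl)oxy]-1-(trimethylsilyl)-6,7-dihydro-5H-cyclopenta[c]pyridine-5-carboxylate
Conditions: CpCo(CO)2 (20 mol%), 15 (4 equiv), degassed toluene, 110 °C, visible-light lamp; 11 and catalyst added by syringe pump; excess 15 recovered
Reagents that add atoms: none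
Why: CpCo(CO)2 loses CO on heating and irradiation, the monovalent cobalt fragment binds both alkynes of 11 and couples them oxidatively to a bicyclic cobaltacyclopentadiene of trivalent cobalt (bond C4a–C7a), the nitrile of 15 inserts into the Co–C4 bond (bond C3–C4), and C–N reductive elimination (bond N2–C1) releases the pyridine and monovalent cobalt. The closest known reaction type is the CpCo-catalysed cocyclisation of α,ω-diynes with nitriles to ring-fused pyridines, known for acrylonitrile-type nitriles reacting at C≡N and for diynes with one silylated terminus. Ring B closes intramolecularly in the oxidative coupling, helped by the three-atom tether with two quaternary carbons, and ring A closes by intermolecular nitrile insertion and reductive elimination, together a metal-templated [2+2+2] cycloaddition. No stereocentre is formed, and C5, C6, the side-chain centre and both alkene geometries are spectators because no bond to them is made or broken. The step needs regioselective nitrile insertion and cross- over self-cyclisation: the SiMe3 group blocks the Co–C1 bond, so the nitrile carbon bonds to C4 and nitrogen ends next to silicon, and slow addition of 11 into excess 15 keeps free diyne scarce. The silyl ether keeps the C5 oxygen from binding cobalt and from retro-aldol cleavage at 110 °C.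

Step 11
Reactants: 16 methyl (5R,6S)-3-[(1E,3E,5S)-3,5-dimethylhepta-1,3-dien-1-yl]-6-methoxy-6-methyl-7-oxo-5-[(triethylsilyl)oxy]-1-(trimethylsilyl)-6,7-dihydro-5H-cyclopenta[c]pyridine-5-carboxylate
Product: 17 methyl (5R,6S)-3-[(1E,3E,5S)-3,5-dimethylhepta-1,3-dien-1-yl]-5-hydroxy-6-methoxy-6-methyl-7-oxo-6,7-dihydro-5H-cyclopenta[c]pyridine-5-carboxylate (CNP0548933.1)
Conditions: Bu4NF (3 equiv), AcOH (3 equiv), THF, 0 °C → rt
Reagents that add atoms: none
Why: Fluoride-induced protodesilylation, which is easy at the position next to a pyridine nitrogen (C1–Si), together with cleavage of the triethylsilyl ether by the same reagent; the acetic acid buffer protonates the C5 alkoxide before it can open ring B by retro-aldol reaction, so C5 and C6 keep their configuration.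

Compound list
1 | (R)-lactic acid | C[C@@H](O)C(=O)O | starting material
2 | (2R,5R)-2-tert-butyl-5-methyl-1,3-dioxolan-4-one | C[C@H]1O[C@@H](C(C)(C)C)OC1=O | intermediate
3 | lithium (2R)-2-tert-butyl-5-methyl-1,3-dioxol-4-olate | CC1=C([O-])O[C@H](C(C)(C)C)O1.[Li+] | intermediate (not isolated)
4 | methyl 2-[(2R,4S)-2-tert-butyl-4-methyl-5-oxo-1,3-dioxolan-4-yl]-2-oxoacetate | C[C@@]1(C(=O)C(=O)OC)O[C@@H](C(C)(C)C)OC1=O | intermediate
5 | methyl (2R)-2-[(2R,4S)-2-tert-butyl-4-methyl-5-oxo-1,3-dioxolan-4-yl]-2-hydroxybut-3-ynoate | C#C[C@](O)(C(=O)OC)[C@]1(C)O[C@@H](C(C)(C)C)OC1=O | intermediate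
6 | methyl (2R)-2-[(2R,4S)-2-tert-butyl-4-methyl-5-oxo-1,3-dioxolan-4-yl]-2-[(triethylsilyl)oxy]but-3-ynoate | C#C[C@](O[Si](CC)(CC)CC)(C(=O)OC)[C@]1(C)O[C@@H](C(C)(C)C)OC1=O | intermediate
7 | ethynyltrimethylsilane | C#C[Si](C)(C)C | starting material
8 | lithium (trimethylsilyl)acetylide | [Li]C#C[Si](C)(C)C | intermediate (not isolated)
9 | lithium (2R,5S)-2-tert-butyl-5-{(2R)-1-methoxy-1-oxo-2-[(triethylsilyl)oxy]but-3-yn-2-yl}-5-methyl-4-[(trimethylsilyl)ethynyl]-1,3-dioxolan-4-olate (C4 configuration not defined) | C#C[C@](O[Si](CC)(CC)CC)(C(=O)OC)[C@]1(C)O[C@@H](C(C)(C)C)OC1([O-])C#C[Si](C)(C)C.[Li+] | intermediate (not isolated)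
10 | methyl (2R,3S)-2-ethynyl-3-hydroxy-3-methyl-4-oxo-2-[(triethylsilyl)oxy]-6-(trimethylsilyl)hex-5-ynoate | C[Si](C)(C)C#CC(=O)[C@@](C)(O)[C@](O[Si](CC)(CC)CC)(C#C)C(=O)OC | intermediate
11 | methyl (2R,3S)-2-ethynyl-3-methoxy-3-methyl-4-oxo-2-[(triethylsilyl)oxy]-6-(trimethylsilyl)hex-5-ynoate | C[Si](C)(C)C#CC(=O)[C@@](C)(OC)[C@](O[Si](CC)(CC)CC)(C#C)C(=O)OC | intermediate
12 | (S)-2-methylbutan-1-ol | CC[C@H](C)CO | starting material
13 | (S)-2-methylbutanal | CC[C@H](C)C=O | intermediate
14 | (2E,4S)-2,4-dimethylhex-2-enal | CC[C@H](C)/C=C(C)/C=O | intermediate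
15 | (2E,4E,6S)-4,6-dimethylocta-2,4-dienenitrile | CC[C@H](C)/C=C(C)/C=C/C#N | intermediate
16 | methyl (5R,6S)-3-[(1E,3E,5S)-3,5-dimethylhepta-1,3-dien-1-yl]-6-methoxy-6-methyl-7-oxo-5-[(triethylsilyl)oxy]-1-(trimethylsilyl)-6,7-dihydro-5H-cyclopenta[c]pyridine-5-carboxylate | CC[C@H](C)/C=C(C)/C=C/c1cc2c(c(n1)[Si](C)(C)C)C(=O)[C@@](C)(OC)[C@@]2(O[Si](CC)(CC)CC)C(=O)OC | intermediate
17 | methyl (5R,6S)-3-[(1E,3E,5S)-3,5-dimethylhepta-1,3-dien-1-yl]-5-hydroxy-6-methoxy-6-methyl-7-oxo-6,7-dihydro-5H-cyclopenta[c]pyridine-5-carboxylate | CC[C@H](C)/C=C(C)/C=C/c1cc2c(cn1)C(=O)[C@@](C)(OC)[C@@]2(O)C(=O)OC | target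

Total steps: 11. Longest linear sequence: 8 steps (steps 1–6, 10 and 11, from (R)-lactic acid); the nitrile branch (steps 7–9) has 3 steps.

Steps most likely to fail

Step 10. What may go wrong: the cobalt may be tied up by the conjugated diene of 15 or spent in self-oligomerisation of the diyne, the nitrile may insert with the opposite orientation, or a C=C bond of 15 may take part instead of C≡N. The fallback sets out from 11, uses 14 in place of 15 and returns at 16. It closes the pyridine with a small activated nitrile and attaches the diene afterwards by olefination. Diyne 11 and chloroacetonitrile are cocyclised with Cp*RuCl(cod) in 1,2-dichloroethane at 60 °C, a catalyst for which α-halonitriles are good partners and which should again place the substituted alkyne terminus next to nitrogen, to give the 3-(chloromethyl)pyridine F1. Michaelis–Arbuzov reaction of F1 with P(OEt)3 at 130 °C gives the pyridylmethyl phosphonate F2. Horner–Wadsworth–Emmons reaction of F2 (NaH, THF, 0 °C) with enal 14 builds the (1E) double bond and gives 16.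

Step 3. What may go wrong: poor or reversed facial selectivity in the acetylide addition, which sets the future C5, or retro-aldol fragmentation of the magnesium aldolate if it warms. The fallback sets out from 2 (through enolate 3) and returns at 5. It introduces the two carbon substituents of the carbinol in the opposite order, so that the same facial bias leads to the other epimer. Enolate 3 is acylated with 3-(trimethylsilyl)propynoyl chloride at −78 °C to give the alkynyl ketone F3. 1-Methoxyvinyllithium (from methyl vinyl ether and t-BuLi, THF, −78 °C) adds to the ketone as a masked methoxycarbonyl anion to give the enol ether carbinol F4. Ozonolysis (O3, CH2Cl2/MeOH, −78 °C; Me2S) converts the methoxyvinyl group into the methyl ester F5. Bu4NF/AcOH in THF at 0 °C removes the alkynyl SiMe3 group and gives 5.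

Step 6. What may go wrong: O-alkylation at a carbinol wedged between two fully substituted carbons may be too slow, so that silyl transfer or decomposition of the ynone takes over on long heating. The fallback sets out from 10 and returns at 16. It postpones the methylation until after the annulation. Hydroxy ynone 10 and nitrile 15 are cocyclised under the conditions of step 10 to give the 6-hydroxy pyridine F6. In F6 the carbinol is tied back in the five-membered ring and no alkyne is left, so Purdie methylation (MeI, Ag2O, MeCN, 40 °C) can be used; the ring nitrogen is shielded by the C1 SiMe3 group, and the product is 16.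

Further compounds
F1 | step 10 | methyl (5R,6S)-3-(chloromethyl)-6-methoxy-6-methyl-7-oxo-5-[(triethylsilyl)oxy]-1-(trimethylsilyl)-6,7-dihydro-5H-cyclopenta[c]pyridine-5-carboxylate | ClCc1cc2c(c(n1)[Si](C)(C)C)C(=O)[C@@](C)(OC)[C@@]2(O[Si](CC)(CC)CC)C(=O)OC
F2 | step 10 | methyl (5R,6S)-3-[(diethoxyphosphoryl)methyl]-6-methoxy-6-methyl-7-oxo-5-[(triethylsilyl)oxy]-1-(trimethylsilyl)-6,7-dihydro-5H-cyclopenta[c]pyridine-5-carboxylate | CCOP(=O)(Cc1cc2c(c(n1)[Si](C)(C)C)C(=O)[C@@](C)(OC)[C@@]2(O[Si](CC)(CC)CC)C(=O)OC)OCC
F3 | step 3 | (2R,5S)-2-tert-butyl-5-methyl-5-[3-(trimethylsilyl)prop-2-ynoyl]-1,3-dioxolan-4-one | C[C@@]1(C(=O)C#C[Si](C)(C)C)O[C@@H](C(C)(C)C)OC1=O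
F4 | step 3 | (2R,5S)-2-tert-butyl-5-[(3S)-3-hydroxy-2-methoxy-5-(trimethylsilyl)pent-1-en-4-yn-3-yl]-5-methyl-1,3-dioxolan-4-one | C=C(OC)[C@@](O)(C#C[Si](C)(C)C)[C@]1(C)O[C@@H](C(C)(C)C)OC1=O
F5 | step 3 | methyl (2R)-2-[(2R,4S)-2-tert-butyl-4-methyl-5-oxo-1,3-dioxolan-4-yl]-2-hydroxy-4-(trimethylsilyl)but-3-ynoate | C[Si](C)(C)C#C[C@](O)(C(=O)OC)[C@]1(C)O[C@@H](C(C)(C)C)OC1=O
F6 | step 6 | methyl (5R,6S)-3-[(1E,3E,5S)-3,5-dimethylhepta-1,3-dien-1-yl]-6-hydroxy-6-methyl-7-oxo-5-[(triethylsilyl)oxy]-1-(trimethylsilyl)-6,7-dihydro-5H-cyclopenta[c]pyridine-5-carboxylate | CC[C@H](C)/C=C(C)/C=C/c1cc2c(c(n1)[Si](C)(C)C)C(=O)[C@@](C)(O)[C@@]2(O[Si](CC)(CC)CC)C(=O)OC
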